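**Strategy.** Everything rests on the C3–C4 bond of the pyran ring (ring C) of the central fisetinidol unit B, whose two carbons carry vicinal hydroxyl and aryl groups and so map onto an alkene. Ring-closing metathesis of an enantioenriched 1-arylallyl ether of a 2-vinylphenol, whose resorcinol ring already carries the terminal fisetinidol unit A, forms this bond as the C3=C4 alkene of a flav-3-ene and closes ring C in one operation. The C2 aryl group then steers cis-dihydroxylation to the opposite face; ionisation at C4 lets C6 of fisetinidol-(4α→8)-catechin enter trans to the 3-OH. The precursor is an open-chain diene ether made by iridium-catalysed allylic etherification.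

Key step: step 9

Assumptions and conventions: (2R,3R)-fustin and 5-(benzyloxy)-2-bromophenol are taken as purchasable catalogue compounds. Units: A = terminal fisetinidol (4→6 linked to B), B = central fisetinidol, C = catechin, D = fisetinidol on C8 of C. Flavan numbering is used, and α is the face of ring C that carries the C2 aryl group. The iridium ligand antipode in step 8 is assumed to be the one that delivers the (S)-configured branched ether.

**Step 1**
Reactants: 1 (+)-fustin
Product: 2 (+)-mollisacacidin, the (2R,3S,4R)-flavan-3,4-diol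
Conditions: NaBH4, EtOH, 0 °C → rt
Reagents that add atoms: none
Why: Borohydride reduction of the flavanone carbonyl, in which hydride adds axially to the half-chair with the C2 and C3 substituents equatorial, so the new 4-OH is equatorial and trans to the 3-OH (2,3-trans-3,4-trans) while C2 and C3 come unchanged from fustin.

**Step 2**
Reactants: 2 (+)-mollisacacidin
Product: 3 7,3',4'-tri-O-benzylmollisacacidin
Conditions: BnBr (3.3 equiv), K2CO3, acetone, rt → 50 °C
Reagents that add atoms: benzyl bromide, BrCc1ccccc1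
Why: Williamson etherification with a weak base that deprotonates only the three phenols, so the aliphatic 3,4-diol stays free.

**Step 3**
Reactants: 3 7,3',4'-tri-O-benzylmollisacacidin; 4 5-(benzyloxy)-2-bromophenol (4 equiv)
Product: 5 tri-O-benzylfisetinidol carrying at C4α the 2-(benzyloxy)-5-bromo-4-hydroxyphenyl group
Conditions: BF3·OEt2 (0.3 equiv), CH2Cl2, −20 → 0 °C
Reagents that add atoms: none
Why: Friedel–Crafts alkylation through the para-benzyloxy-stabilised C4 cation with loss of water, in which the phenol reacts para to its OH (the bromine blocks the position para to the benzyloxy group) and enters trans to the 3-OH, which should set the 4α centre of unit A, while the excess phenol suppresses self-condensation of 3.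

**Step 4**
Reactants: 5 bromophenol adduct
Product: 6 vinylphenol (5 with ethenyl in place of bromine)
Conditions: vinylboronic acid pinacol ester (1.5 equiv), Pd(OAc)2 (5 mol %), SPhos (10 mol %), K3PO4, dioxane/H2O, 80 °C
Reagents that add atoms: vinylboronic acid pinacol ester, C=CB1OC(C)(C)C(C)(C)O1
Why: Suzuki–Miyaura coupling of the aryl bromide, which tolerates the free phenol and the secondary alcohol under aqueous phosphate and touches no stereocentre.

**Step 5**
Reactants: 7 3,4-bis(benzyloxy)benzaldehyde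
Product: 8 ethyl (E)-3-[3,4-bis(benzyloxy)phenyl]prop-2-enoate
Conditions: triethyl phosphonoacetate, NaH, THF, 0 °C → rt
Reagents that add atoms: triethyl phosphonoacetate, CCOC(=O)CP(=O)(OCC)OCC
Why: Horner–Wadsworth–Emmons olefination, which gives the (E)-cinnamate from the stabilised phosphonate anion.

**Step 6**
Reactants: 8 ethyl (E)-cinnamate
Product: 9 (E)-3-[3,4-bis(benzyloxy)phenyl]prop-2-en-1-ol
Conditions: i-Bu2AlH (2.2 equiv), CH2Cl2, −78 °C; aq. KNaC4H4O6 (potassium sodium tartrate)
Reagents that add atoms: none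
Why: 1,2-Reduction of the conjugated ester by the aluminium hydride, which leaves the alkene geometry and the benzyl ethers untouched.

**Step 7**
Reactants: 9 (E)-cinnamyl alcohol
Product: 10 (E)-3-[3,4-bis(benzyloxy)phenyl]prop-2-en-1-yl methyl carbonate
Conditions: ClCO2Me, pyridine, CH2Cl2, 0 °C
Reagents that add atoms: methyl chloroformate, COC(=O)Cl
Why: Acylation of the primary allylic alcohol with a chloroformate gives the linear carbonate that iridium catalysis requires.

**Step 8**
Reactants: 6 vinylphenol; 10 cinnamyl methyl carbonate (1.2 equiv)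
Product: 12 (S)-1-arylallyl 2-vinylaryl diene ether, via lithium phenoxide 11 (not isolated)
Conditions: LiN(SiMe3)2 (1.0 equiv), THF, 0 °C; then 10, [Ir(cod)Cl]2 (2 mol %), (Sa,Sc,Sc)-binaphthol N,N-bis(1-phenylethyl)phosphoramidite (4 mol %, preactivated with n-PrNH2), THF, 25–40 °C
Reagents that add atoms: none
Why: Iridium-catalysed asymmetric allylic etherification, in which the cyclometalated iridium phosphoramidite ionises the linear carbonate and the phenoxide attacks the aryl-bearing allyl terminus, so the branched ether should form with the (S) centre (C2 of unit B) set by the ligand antipode chosen for that sense of induction.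

**Step 9**
Reactants: 12 diene ether
Product: 13 flav-3-ene: (2S)-7-(benzyloxy)-2-[3,4-bis(benzyloxy)phenyl]-2H-chromene carrying unit A at C6
Conditions: second-generation Grubbs catalyst, (H2IMes)(PCy3)Cl2Ru=CHPh (5 mol %), CH2Cl2 (0.01 M), 40 °C, argon, dark
Reagents that add atoms: none
Why: Ring-closing olefin metathesis by the metallacyclobutane mechanism: the ruthenium alkylidene loads onto the monosubstituted allyl ether alkene, the resulting carbene adds across the ortho vinyl group, and cycloreversion expels ethene and leaves the C3=C4 bond of unit B. The closest known reaction type is the metathesis of 2-(allyloxy)styrenes to 2H-chromenes. Ring C closes as a six-membered ring between two terminal alkene carbons, both of which end up inside the ring, and loss of ethene makes the closure irreversible. No stereocentre is formed; the C2 centre from step 8 takes no part and is kept, and its aryl group later differentiates the two faces of the new alkene for step 10. The step needs cyclisation to win over cross-metathesis and over migration of the allyl ether double bond, which the ortho 1,6-diene geometry, high dilution and the absence of any other alkene should secure. Light and acid are excluded so that the 2H-chromene does not open to the ortho-quinone methide or ionise at C2–O1, either of which would scramble C2.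

**Step 10**
Reactants: 13 flav-3-ene
Product: 14 cis-diol: (2R,3S,4S)-2,3-trans-3,4-cis-flavan-3,4-diol of unit B carrying unit A at C6
Conditions: OsO4 (4 mol %), N-methylmorpholine N-oxide (1.5 equiv), acetone/THF/H2O, 0 °C → rt
Reagents that add atoms: N-methylmorpholine N-oxide, C[N+]1([O-])CCOCC1; water, O
Why: Catalytic cis-dihydroxylation by (3+2) addition of OsO4 to the face opposite the C2 aryl group, which should place 3-OH and 4-OH both on the β face (2,3-trans-3,4-cis).

**Step 11**
Reactants: 2 (+)-mollisacacidin; 15 (+)-catechin (4 equiv)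
Product: 16 fisetinidol-(4α→8)-catechin
Conditions: 0.1 M aq. HCl, rt, N2; Sephadex LH-20 (EtOH)
Reagents that add atoms: none
Why: Biomimetic acid-catalysed Friedel–Crafts condensation with loss of water, in which the C4 cation (para-quinone methide) of the flavan-3,4-diol should be captured by the phloroglucinol ring of catechin mainly at C8 and trans to the 3-OH (4α), with the excess catechin limiting further substitution.

**Step 12**
Reactants: 14 cis-diol; 16 fisetinidol-(4α→8)-catechin (2 equiv)
Product: 17 hexa-O-benzyl tetraflavanoid (the target with benzyl ethers on O7, O3' and O4' of units A and B)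
Conditions: BF3·OEt2 (0.5 equiv), anhydrous 1,4-dioxane, 10 → 25 °C; Sephadex LH-20
Reagents that add atoms: none
Why: Friedel–Crafts coupling through the C4 benzylic cation of unit B with loss of water, for which C6 is the only open position on the free phloroglucinol ring of 16 and much more nucleophilic than any resorcinol-type ring, while attack trans to the 3-OH of the 2,3-trans cation should set the 4α (3,4-trans) centre of unit B.

**Step 13**
Reactants: 17 hexa-O-benzyl tetraflavanoid
Product: 18 target, fisetinidol-(4α→6)-fisetinidol-(4α→6)-catechin-(8←4α)-fisetinidol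
Conditions: H2 (1 atm), Pd(OH)2/C, THF/MeOH/H2O, rt; Sephadex LH-20
Reagents that add atoms: none
Why: Hydrogenolysis of the six benzyl aryl ethers under neutral conditions, which should leave the diarylmethine C4–aryl bonds, the pyran C2–O1 bonds and all stereocentres untouched.

**Compound list**

1 | (+)-fustin, (2R,3R)-3,7-dihydroxy-2-(3,4-dihydroxyphenyl)chroman-4-one | Oc1ccc2c(c1)O[C@H](c1ccc(O)c(O)c1)[C@@H](O)C2=O | starting material
2 | (+)-mollisacacidin, (2R,3S,4R)-2-(3,4-dihydroxyphenyl)chromane-3,4,7-triol | Oc1ccc2c(c1)O[C@H](c1ccc(O)c(O)c1)[C@@H](O)[C@@H]2O | intermediate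
3 | (2R,3S,4R)-7-(benzyloxy)-2-[3,4-bis(benzyloxy)phenyl]chromane-3,4-diol | c1ccccc1COc1ccc2c(c1)O[C@H](c1ccc(OCc3ccccc3)c(OCc3ccccc3)c1)[C@@H](O)[C@@H]2O | intermediate
4 | 5-(benzyloxy)-2-bromophenol | Oc1cc(OCc2ccccc2)ccc1Br | starting material
5 | (2R,3S)-2,3-trans-3,4-trans-7-(benzyloxy)-2-[3,4-bis(benzyloxy)phenyl]-4α-[2-(benzyloxy)-5-bromo-4-hydroxyphenyl]chroman-3-ol | c1ccccc1COc1ccc2c(c1)O[C@H](c1ccc(OCc3ccccc3)c(OCc3ccccc3)c1)[C@@H](O)[C@@H]2c1cc(Br)c(O)cc1OCc1ccccc1 | intermediate
6 | (2R,3S)-2,3-trans-3,4-trans-7-(benzyloxy)-2-[3,4-bis(benzyloxy)phenyl]-4α-[2-(benzyloxy)-5-ethenyl-4-hydroxyphenyl]chroman-3-ol | c1ccccc1COc1ccc2c(c1)O[C@H](c1ccc(OCc3ccccc3)c(OCc3ccccc3)c1)[C@@H](O)[C@@H]2c1cc(C=C)c(O)cc1OCc1ccccc1 | intermediate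
7 | 3,4-bis(benzyloxy)benzaldehyde | O=Cc1ccc(OCc2ccccc2)c(OCc2ccccc2)c1 | starting material
8 | ethyl (E)-3-[3,4-bis(benzyloxy)phenyl]prop-2-enoate | CCOC(=O)/C=C/c1ccc(OCc2ccccc2)c(OCc2ccccc2)c1 | intermediate
9 | (E)-3-[3,4-bis(benzyloxy)phenyl]prop-2-en-1-ol | OC/C=C/c1ccc(OCc2ccccc2)c(OCc2ccccc2)c1 | intermediate
10 | (E)-3-[3,4-bis(benzyloxy)phenyl]prop-2-en-1-yl methyl carbonate | COC(=O)OC/C=C/c1ccc(OCc2ccccc2)c(OCc2ccccc2)c1 | intermediate
11 | lithium phenoxide of 6 | c1ccccc1COc1ccc2c(c1)O[C@H](c1ccc(OCc3ccccc3)c(OCc3ccccc3)c1)[C@@H](O)[C@@H]2c1cc(C=C)c([O-])cc1OCc1ccccc1.[Li+] | intermediate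
12 | diene ether: 6 etherified on the phenol oxygen with the (S)-1-[3,4-bis(benzyloxy)phenyl]prop-2-en-1-yl group | c1ccccc1COc1ccc2c(c1)O[C@H](c1ccc(OCc3ccccc3)c(OCc3ccccc3)c1)[C@@H](O)[C@@H]2c1cc(C=C)c(O[C@H](c2ccc(OCc3ccccc3)c(OCc3ccccc3)c2)C=C)cc1OCc1ccccc1 | intermediate
13 | flav-3-ene: (2S)-7-(benzyloxy)-2-[3,4-bis(benzyloxy)phenyl]-2H-chromene carrying at C6 the tri-O-benzylfisetinidol-4α-yl unit A | c1ccccc1COc1ccc2c(c1)O[C@H](c1ccc(OCc3ccccc3)c(OCc3ccccc3)c1)[C@@H](O)[C@@H]2c1cc2c(cc1OCc1ccccc1)O[C@H](c1ccc(OCc3ccccc3)c(OCc3ccccc3)c1)C=C2 | intermediate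
14 | cis-diol: (2R,3S,4S)-7-(benzyloxy)-2-[3,4-bis(benzyloxy)phenyl]chromane-3,4-diol (2,3-trans-3,4-cis) carrying at C6 the tri-O-benzylfisetinidol-4α-yl unit A | c1ccccc1COc1ccc2c(c1)O[C@H](c1ccc(OCc3ccccc3)c(OCc3ccccc3)c1)[C@@H](O)[C@@H]2c1cc2c(cc1OCc1ccccc1)O[C@H](c1ccc(OCc3ccccc3)c(OCc3ccccc3)c1)[C@@H](O)[C@H]2O | intermediate
15 | (+)-catechin, (2R,3S) | Oc1cc(O)c2c(c1)O[C@H](c1ccc(O)c(O)c1)[C@@H](O)C2 | starting material
16 | fisetinidol-(4α→8)-catechin | c1c(O)c2c(c([C@@H]3c4ccc(O)cc4O[C@H](c4ccc(O)c(O)c4)[C@H]3O)c1O)O[C@H](c1ccc(O)c(O)c1)[C@@H](O)C2 | intermediate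
17 | hexa-O-benzyl tetraflavanoid: target with benzyl ethers on O7, O3' and O4' of units A and B | c1ccccc1COc1ccc2c(c1)O[C@H](c1ccc(OCc3ccccc3)c(OCc3ccccc3)c1)[C@@H](O)[C@@H]2c1cc2c(cc1OCc1ccccc1)O[C@H](c1ccc(OCc3ccccc3)c(OCc3ccccc3)c1)[C@@H](O)[C@@H]2c1c(O)c2c(c([C@@H]3c4ccc(O)cc4O[C@H](c4ccc(O)c(O)c4)[C@H]3O)c1O)O[C@H](c1ccc(O)c(O)c1)[C@@H](O)C2 | intermediate
18 | CNP0263622.1, fisetinidol-(4α→6)-fisetinidol-(4α→6)-catechin-(8←4α)-fisetinidol | Oc1ccc2c(c1)O[C@H](c1ccc(O)c(O)c1)[C@@H](O)[C@@H]2c1cc2c(cc1O)O[C@H](c1ccc(O)c(O)c1)[C@@H](O)[C@@H]2c1c(O)c2c(c([C@@H]3c4ccc(O)cc4O[C@H](c4ccc(O)c(O)c4)[C@H]3O)c1O)O[C@H](c1ccc(O)c(O)c1)[C@@H](O)C2 | target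

**Count**

Total steps: 13. Longest linear sequence: 9 steps (1, 2, 3, 4, 8, 9, 10, 12, 13).

**Steps most likely to fail**

1. Step 12. Capture of the unit B cation by the hindered C6 of 16 may be slow in a medium that must dissolve both a hexabenzyl ether and a polyphenol. Self-condensation of 14 at C6 of its unit A and attack from the β face could then gain ground. The fallback sets out from 16 and couples fully protected partners in an aprotic Lewis-acid regime. Exhaustive phenol benzylation (BnBr, K2CO3, DMF) should give hepta-O-benzyl-fisetinidol-(4α→8)-catechin F1. Coupling of 14 with F1 (3 equiv) under Me3SiOTf in CH2Cl2 at −40 °C should give the trideca-O-benzyl tetraflavanoid F2. Hydrogenolysis of F2 (H2, Pd(OH)2/C) comes back to the route at 18.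

2. Step 3. The bromine lowers the nucleophilicity of 4, so the cation from 3 may instead be captured by ring A of a second molecule of 3 and give oligomers. The fallback sets out from 3 and uses unsubstituted resorcinol, which is far more nucleophilic and reacts at its least hindered doubly activated position. BF3·OEt2-catalysed condensation with resorcinol (10 equiv) should give the 4α-(2,4-dihydroxyphenyl) adduct F3. Magnesium-mediated ortho-formylation (MgCl2, Et3N, paraformaldehyde, MeCN, reflux) next to the OH para to the flavanyl group should give the salicylaldehyde F4. Benzylation of the OH that is not hydrogen-bonded to the aldehyde (BnBr 1.05 equiv, K2CO3, acetone) should give the 4-O-benzyl salicylaldehyde F5. Wittig methylenation (Ph3P=CH2 in excess, made in the flask from Ph3PCH3Br and KOt-Bu, THF) comes back to the route at 6.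

3. Step 8. The electron-rich cinnamyl carbonate may ionise outside the chiral pocket, giving linear ether and lower stereocontrol at C2 of unit B, or the ortho-substituted phenoxide may react slowly. The fallback sets out from 7 and moves the stereocontrol to a carbinol. Catalytic asymmetric vinylation (Zn(CH=CH2)2, chiral amino alcohol such as 3-exo-morpholinoisoborneol in the antipode that gives the (R) carbinol, toluene, 0 °C) should give (R)-1-[3,4-bis(benzyloxy)phenyl]prop-2-en-1-ol F6. Mitsunobu etherification of 6 with F6 (PPh3, DIAD, toluene, −20 °C, the low temperature and nonpolar solvent chosen to disfavour ionisation) should proceed with inversion and comes back to the route at 12. Because unit A is enantiopure, any C2 epimer is a diastereomer and can be removed by chromatography.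

**Further compounds**

F1 | step 12 | hepta-O-benzyl-fisetinidol-(4α→8)-catechin | c1c(OCc5ccccc5)c2c(c([C@@H]3c4ccc(OCc5ccccc5)cc4O[C@H](c4ccc(OCc5ccccc5)c(OCc5ccccc5)c4)[C@H]3O)c1OCc1ccccc1)O[C@H](c1ccc(OCc3ccccc3)c(OCc3ccccc3)c1)[C@@H](O)C2
F2 | step 12 | trideca-O-benzyl tetraflavanoid (all phenols of 18 as benzyl ethers) | c1ccccc1COc1ccc2c(c1)O[C@H](c1ccc(OCc3ccccc3)c(OCc3ccccc3)c1)[C@@H](O)[C@@H]2c1cc2c(cc1OCc1ccccc1)O[C@H](c1ccc(OCc3ccccc3)c(OCc3ccccc3)c1)[C@@H](O)[C@@H]2c1c(OCc5ccccc5)c2c(c([C@@H]3c4ccc(OCc5ccccc5)cc4O[C@H](c4ccc(OCc5ccccc5)c(OCc5ccccc5)c4)[C@H]3O)c1OCc1ccccc1)O[C@H](c1ccc(OCc3ccccc3)c(OCc3ccccc3)c1)[C@@H](O)C2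
F3 | step 3 | tri-O-benzylfisetinidol carrying at C4α the 2,4-dihydroxyphenyl group | c1ccccc1COc1ccc2c(c1)O[C@H](c1ccc(OCc3ccccc3)c(OCc3ccccc3)c1)[C@@H](O)[C@@H]2c1ccc(O)cc1O
F4 | step 3 | tri-O-benzylfisetinidol carrying at C4α the 5-formyl-2,4-dihydroxyphenyl group | c1ccccc1COc1ccc2c(c1)O[C@H](c1ccc(OCc3ccccc3)c(OCc3ccccc3)c1)[C@@H](O)[C@@H]2c1cc(C=O)c(O)cc1O
F5 | step 3 | tri-O-benzylfisetinidol carrying at C4α the 2-(benzyloxy)-5-formyl-4-hydroxyphenyl group | c1ccccc1COc1ccc2c(c1)O[C@H](c1ccc(OCc3ccccc3)c(OCc3ccccc3)c1)[C@@H](O)[C@@H]2c1cc(C=O)c(O)cc1OCc1ccccc1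
F6 | step 8 | (R)-1-[3,4-bis(benzyloxy)phenyl]prop-2-en-1-ol | O[C@H](C=C)c1ccc(OCc2ccccc2)c(OCc2ccccc2)c1
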